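**Remark (numbering):** C1 is the lactone carbonyl; the ring runs C1–C8, the oxazole nitrogen (ring member 9), oxazole C2 = C10, C11–C17, and the ring oxygen on C17. Oxazole C5 is called C9 and the side chain is C18–C25.

## The problem

CNP0112511.2 (33) is an 18-membered macrolactone with an embedded 2,4-disubstituted oxazole. The ring carries a 2E enoate and a 6E trisubstituted alkene on oxazole C4; C17 carries a side chain with an 18E trisubstituted and a 21Z disubstituted alkene, separated by the C20 methylene, that ends in a tertiary α-hydroxy acid (C24, C25). The seven stereocentres fall into three isolated groups: C4/C5 (syn methyl/hydroxyl), the set C13 (methyl), C15 (methoxy), C16 (hydroxyl), C17 (acyloxy), and the quaternary C24. C15, C16 and C17 are contiguous and can control one another, but C13 is insulated from C15 by a methylene and is hard to set by acyclic induction; C4/C5 and C24 are too remote and must come from a reagent or a purchased centre. Alkene geometry must be solved four times, twice for trisubstituted alkenes. The fragile sites are the mono-acylated 16,17-diol (acyl shift to O16 under base), the doubly allylic C20 methylene, the C5 carbinol allylic to the alkenyl-oxazole, the enoate and the free acid, so the last steps must be near neutral and the protecting groups are all silicon-based. The feature that opens the key step is that C10 is at the carboxylic acid level, C15 bears oxygen, and C13 sits midway on the chain C10–C11–C12–C13–C14–C15: a C10–C15 bond in place of the C15–O bond gives 4-methylcyclohexanone, whose α-carbon is C15, so C15–C16 becomes an aldol bond to a three-carbon aldehyde (C16–C18) that already holds C17.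

## Retrosynthesis

**Side chain (C20–C21).** Target 33 is traced to its silyl-protected form 32 (two TBS ethers, one 2-(trimethylsilyl)ethyl ester), and 32 to the enyne 31 by syn semi-hydrogenation. Cutting C20–C21 of 31 gives the primary allylic bromide 26 and the terminal alkyne 30. A Wittig cut at C21=C22 would need a β,γ-unsaturated aldehyde or a homoallylic ylide on the macrolide, both prone to conjugation. The forward reaction must substitute at C20 without allylic transposition, and the Z alkene arrives only after the ring is closed.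

**Ring closure (C2=C3).** Bromide 26 comes from alcohol 25 and enal 24. The ring of 24 is cut at C2=C3 by ring-closing metathesis, giving the acrylate 23 with a C3 vinyl group. Lactonisation at O17 would need a seco acid and a differentiated 16,17-diol; a phosphonate closure would need a C3 aldehyde and several extra redox and protecting-group steps. The metathesis needs the C3 vinyl and the acrylate to be the only reactive alkenes, which is why the skipped diene is added later and C18=C19 is carried as an electron-poor trisubstituted enal.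

**C17/C18 (ester and enal).** Acrylate 23 is cut at O17–C1 to the hydroxy enal 22, and 22 at C18=C19 to the 17,18-diol 20, which is the deprotected acetonide 19. The acylation installs C1–C2 and doubles as the protection of O17, so no protecting group is spent on this oxygen. The forward step must oxidise only the primary hydroxyl and give the E alkene.

**C4–C5.** Silyl ether 19 comes from alcohol 18, which is cut at C4–C5 to the enal 17 and a (Z)-crotyl unit. An auxiliary-based syn aldol would also set C4/C5 but delivers C3 at the carboxyl level; the crotylboration gives C3 directly as the vinyl group that the metathesis needs.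

**C6=C7 and the C7 methyl.** Enal 17 is traced through alcohol 16 and ester 15 to methyl ketone 14 (olefination at C6=C7), and 14 to the oxazole ester 12 (C7–CH3 bond). The ketone is the simple partner, so the E geometry rests on a phosphonoacetate, not on a complex fragment.

**Oxazole.** Ester 12 is cut at the O–C10 and N–C10 bonds to the serine amide 10, hence to acid 8 and amine 9. This puts C10 at the acid level, where the next disconnection needs it.

**C15–O and C10.** Acid 8 comes from ester 7, alcohol 6 and the seven-membered lactone 5. Lactone 5 is the Baeyer–Villiger product of ketone 4, so the C15–O bond and the C10 carboxyl are both traced to one C10–C15 bond. C13 thereby becomes the 4-substituent of a cyclohexanone and is no longer a remote acyclic centre.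

**C15–C16 (key).** Ketone 4 is the silyl ether of aldol 3, which is cut at C15–C16 to the achiral ketone 1 and the aldehyde 2. Both are commercial. The forward reaction, under enamine catalysis by a chiral amino acid, must choose one of two enantiotopic α-carbons, one enamine face and one aldehyde face.

**Alkyne 30.** Ester 30 comes from acid 29 and diol 28, which is cut at C22–C23 to the epoxide 27. C24 is bought, and the forward opening does not touch it.

## Roads not taken

**Alternative 1: Stille macrocyclisation at C7–C8.** The ring is cut between C7 and oxazole C4. The open-chain ester A2, with an oxazol-4-yl triflate and an (E)-alkenyl tributylstannane, would be closed with Pd(PPh3)4, CuI and LiCl to the protected macrolide A1.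
- Merits: the C1–C7 acid and the oxazole alcohol are made separately and joined by esterification, and the 6E geometry is fixed in the stannane and kept in the coupling.
- Weak points: the α-methyl alkenylstannane transmetalates slowly and can protodestannylate; oxidative addition to an electron-rich oxazol-4-yl triflate is sluggish; both must work at high dilution on the most advanced intermediate, with the skipped diene present. The step also says nothing about C13–C17.
- Comparison: this road is more convergent and would shorten the longest linear sequence; that is a real advantage. The chosen plan sets against it an easier ring-closing bond (a disubstituted enoate), no tin, and a first step that sets three stereocentres from two commercial compounds.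

**Alternative 2: glycolate Ireland–Claisen rearrangement for C4, C5 and C2=C3.** The cut is C4–C5. Ester A4 would be converted with KN(SiMe3)2 and Me3SiCl into its chelated Z silyl ketene acetal, which rearranges through a chair to acid A3.
- Merits: one step sets C4, C5 and the 2E alkene by chirality transfer from a single carbinol, with no stoichiometric chiral reagent.
- Weak points: A3 has C1 as a silyl ether and C6 as an acid, so both ends need redox adjustment. The hard bond, C6=C7, would then be made from an epimerisable α-alkoxy aldehyde and a secondary oxazolyl-ethyl phosphorus reagent, with no reliable E control.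
- Comparison: for C4/C5 alone this is as good as the crotylboration and better in atom economy. The chosen plan sets against it that C6=C7 is made first, from a methyl ketone, and that C4/C5 then cost one step on the main chain and give C3 at the oxidation level the ring closure uses.

**Alternative 3: self-regenerating alkylation for C24.** The cut is C23–C24. The cis acetal A6 of the hydroxy acid A8 would be deprotonated with LiN(iPr)2 and alkylated by the bromide A7, trans to the tert-butyl group, to give A5.
- Merits: C24 comes from a cheap hydroxy acid with dependable diastereocontrol, and A5 already holds C18–C25 with an alkenyl iodide for a late union.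
- Weak points: the union would create C17 by adding an alkenyl metal to an aldehyde next to C16, with uncertain facial control. The propargylic bromide can react by SN2′, and the acetal must later be opened beside a macrolactone.
- Comparison: for C24 itself this is at least as short as the chosen fragment synthesis (three steps from a purchased epoxide). The chosen plan sets against it that C17 is fixed in the first step by the aldehyde 2 and is never formed by a late carbonyl addition.

Key step: step 1

## Route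

Remark: aldehyde 2 loses configurational purity on storage and is assumed to be used freshly distilled.

Abbreviations used in names:
- R* = (3S,5S,6R)-6-[(tert-butyldimethylsilyl)oxy]-6-[(4S)-2,2-dimethyl-1,3-dioxolan-4-yl]-5-methoxy-3-methylhexyl (C11–C18, bound through C11).
- Q = 4-{(2E,4R,5S)-4-[(tert-butyldimethylsilyl)oxy]-5-methylhepta-2,6-dien-2-yl}-1,3-oxazol-2-yl (C3–C10, bound through oxazole C2).
- "core" = the 18-membered ring of 33 with tert-butyldimethylsilyl ethers on O5 and O16, (2E,6E,4S,5R,13S,15S,16R,17S), bound through C17.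

Step 1
Reactants: 1 4-methylcyclohexan-1-one; 2 (4S)-2,2-dimethyl-1,3-dioxolane-4-carbaldehyde
Product: 3 (2S,4S)-2-{(R)-[(4S)-2,2-dimethyl-1,3-dioxolan-4-yl](hydroxy)methyl}-4-methylcyclohexan-1-one
Conditions: L-proline (30 mol %), DMF, 4 °C; 1 in excess
Reagents that add atoms: none
Why: Proline-catalysed direct aldol reaction by enamine catalysis; the closest known types are the L-proline desymmetrising aldol of 4-substituted cyclohexanones and the proline aldol of cyclic ketones with glyceraldehyde acetonide. Ketone 1 condenses with the catalyst to an enamine, and the carboxylic acid hydrogen-bonds the aldehyde oxygen in a chair-like transition state in which the anti enamine adds to the re face of the aldehyde, which gives the anti aldol with C15 (ring C2) S and C16 R. No ring is closed; one C–C bond (C15–C16) is formed. The choice between the enantiotopic α-carbons, and with it C13, follows from the half-chair enamine that keeps the 4-methyl pseudo-equatorial and is attacked axially, so the new substituent and the methyl end up trans (2S,4S). C17 is already present in 2, and the Felkin–Anh preference of the α-alkoxy aldehyde is for the same aldehyde face that L-proline selects, so the 16,17-anti isomer is the matched product. The step needs four selectivities at once (enantiotopic carbon, enamine face, aldehyde face, no enolisation of 2); they are secured by the matched catalyst–aldehyde pair, excess ketone, low temperature and fresh 2. The kinetic 2,4-trans product is carried on at once so that C15 cannot epimerise.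

Step 2
Reactants: 3 (2S,4S)-2-{(R)-[(4S)-2,2-dimethyl-1,3-dioxolan-4-yl](hydroxy)methyl}-4-methylcyclohexan-1-one
Product: 4 (2S,4S)-2-{(R)-[(tert-butyldimethylsilyl)oxy][(4S)-2,2-dimethyl-1,3-dioxolan-4-yl]methyl}-4-methylcyclohexan-1-one
Conditions: TBSOTf, 2,6-lutidine, CH2Cl2, −78 °C
Reagents that add atoms: tert-butyldimethylsilyl triflate, CC(C)(C)[Si](C)(C)OS(=O)(=O)C(F)(F)F
Why: Silyl ether formation on a hindered secondary alcohol; at −78 °C with 2,6-lutidine O-silylation should outrun enol silane formation and retro-aldol cleavage, and the acetonide is untouched.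

Step 3
Reactants: 4 (2S,4S)-2-{(R)-[(tert-butyldimethylsilyl)oxy][(4S)-2,2-dimethyl-1,3-dioxolan-4-yl]methyl}-4-methylcyclohexan-1-one
Product: 5 (5S,7S)-7-{(R)-[(tert-butyldimethylsilyl)oxy][(4S)-2,2-dimethyl-1,3-dioxolan-4-yl]methyl}-5-methyloxepan-2-one
Conditions: mCPBA, NaHCO3, CH2Cl2, 0 °C → rt
Reagents that add atoms: 3-chloroperoxybenzoic acid, OOC(=O)c1cccc(Cl)c1
Why: Baeyer–Villiger oxidation; the more substituted α-carbon (C15, secondary) migrates in preference to C11 (primary) and with retention, which turns the C10–C15 bond into the C15–O bond of the lactone. The buffer protects the acetonide, and no alkene is present yet.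

Step 4
Reactants: 5 (5S,7S)-7-{(R)-[(tert-butyldimethylsilyl)oxy][(4S)-2,2-dimethyl-1,3-dioxolan-4-yl]methyl}-5-methyloxepan-2-one
Product: 6 methyl (4S,6S,7R)-7-[(tert-butyldimethylsilyl)oxy]-7-[(4S)-2,2-dimethyl-1,3-dioxolan-4-yl]-6-hydroxy-4-methylheptanoate
Conditions: K2CO3 (0.3 equiv), MeOH, 0 °C; AcOH quench
Reagents that add atoms: methanol, CO
Why: Base-catalysed transesterification opens the ε-lactone, and in methanol the equilibrium lies on the open side; brief contact with catalytic carbonate at 0 °C and an acidic quench are chosen to keep the silyl group on O16.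

Step 5
Reactants: 6 methyl (4S,6S,7R)-7-[(tert-butyldimethylsilyl)oxy]-7-[(4S)-2,2-dimethyl-1,3-dioxolan-4-yl]-6-hydroxy-4-methylheptanoate
Product: 7 methyl (4S,6S,7R)-7-[(tert-butyldimethylsilyl)oxy]-7-[(4S)-2,2-dimethyl-1,3-dioxolan-4-yl]-6-methoxy-4-methylheptanoate
Conditions: Me3OBF4, 1,8-bis(dimethylamino)naphthalene, CH2Cl2, 0 °C → rt
Reagents that add atoms: trimethyloxonium tetrafluoroborate, C[O+](C)C.F[B-](F)(F)F
Why: O-Alkylation of the alcohol with an oxonium salt and a non-nucleophilic base; no alkoxide is formed, so silyl migration, elimination and ester cleavage are avoided.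

Step 6
Reactants: 7 methyl (4S,6S,7R)-7-[(tert-butyldimethylsilyl)oxy]-7-[(4S)-2,2-dimethyl-1,3-dioxolan-4-yl]-6-methoxy-4-methylheptanoate
Product: 8 (4S,6S,7R)-7-[(tert-butyldimethylsilyl)oxy]-7-[(4S)-2,2-dimethyl-1,3-dioxolan-4-yl]-6-methoxy-4-methylheptanoic acid
Conditions: LiOH·H2O, THF/MeOH/H2O, 0 °C → rt; then 0.5 M HCl to pH 4 at 0 °C
Reagents that add atoms: lithium hydroxide, [Li+].[OH-]
Why: Saponification of an unhindered methyl ester; the secondary silyl ether and the acetonide are stable to hydroxide, and the cold, mild acidification spares the acetonide.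

Step 7
Reactants: 8 (4S,6S,7R)-7-[(tert-butyldimethylsilyl)oxy]-7-[(4S)-2,2-dimethyl-1,3-dioxolan-4-yl]-6-methoxy-4-methylheptanoic acid; 9 methyl L-serinate hydrochloride
Product: 10 methyl N-{(4S,6S,7R)-7-[(tert-butyldimethylsilyl)oxy]-7-[(4S)-2,2-dimethyl-1,3-dioxolan-4-yl]-6-methoxy-4-methylheptanoyl}-L-serinate
Conditions: EDC·HCl, HOBt, N-methylmorpholine, CH2Cl2, 0 °C → rt
Reagents that add atoms: none
Why: Carbodiimide/HOBt amide coupling; N-acylation is much faster than O-acylation, so the serine hydroxyl needs no protection.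

Step 8
Reactants: 10 methyl N-{(4S,6S,7R)-7-[(tert-butyldimethylsilyl)oxy]-7-[(4S)-2,2-dimethyl-1,3-dioxolan-4-yl]-6-methoxy-4-methylheptanoyl}-L-serinate
Product: 12 methyl 2-R*-1,3-oxazole-4-carboxylate, via oxazoline ester 11 (not isolated)
Conditions: (MeOCH2CH2)2NSF3 (Deoxo-Fluor), CH2Cl2, −20 °C; then BrCCl3, DBU, 0 °C → rt
Reagents that add atoms: none
Why: Cyclodehydration of the β-hydroxy amide with an aminosulfur trifluoride gives the oxazoline, and bromination/dehydrobromination with BrCCl3 and DBU aromatises it, which the C4 ester makes possible by acidifying H4 (one-pot oxazole synthesis from serine amides). The serine stereocentre is destroyed on purpose.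

Step 9
Reactants: 12 methyl 2-R*-1,3-oxazole-4-carboxylate
Product: 14 1-(2-R*-1,3-oxazol-4-yl)ethan-1-one, via Weinreb amide 13 (not isolated)
Conditions: MeNHOMe·HCl, iPrMgCl, THF, −20 °C; then MeMgBr, 0 °C; aq. NH4Cl
Reagents that add atoms: methylmagnesium bromide, C[Mg]Br; N,O-dimethylhydroxylamine hydrochloride, Cl.CNOC (its atoms are in 13 only)
Why: Ester-to-ketone conversion through the Weinreb amide; the magnesium amide transamidates the ester, and the Grignard reagent adds only once because the chelated tetrahedral intermediate persists until work-up.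

Step 10
Reactants: 14 1-(2-R*-1,3-oxazol-4-yl)ethan-1-one
Product: 15 ethyl (2E)-3-(2-R*-1,3-oxazol-4-yl)but-2-enoate
Conditions: (EtO)2P(O)CH2CO2Et, NaH, THF, 0 → 50 °C
Reagents that add atoms: triethyl phosphonoacetate, CCOC(=O)CP(=O)(OCC)OCC
Why: Horner–Wadsworth–Emmons olefination of a heteroaryl methyl ketone; reversible addition and elimination place the ester trans to the oxazole (6E), and any Z isomer should be separable by chromatography.

Step 11
Reactants: 15 ethyl (2E)-3-(2-R*-1,3-oxazol-4-yl)but-2-enoate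
Product: 16 (2E)-3-(2-R*-1,3-oxazol-4-yl)but-2-en-1-ol
Conditions: iBu2AlH, CH2Cl2, −78 °C; aq. potassium sodium tartrate
Reagents that add atoms: none
Why: 1,2-Reduction of the enoate to the allylic alcohol with an aluminium hydride at low temperature; oxazole, silyl ether and acetonide are inert.

Step 12
Reactants: 16 (2E)-3-(2-R*-1,3-oxazol-4-yl)but-2-en-1-ol
Product: 17 (2E)-3-(2-R*-1,3-oxazol-4-yl)but-2-enal
Conditions: MnO2, CH2Cl2, rt
Reagents that add atoms: none
Why: Allylic oxidation with activated MnO2 stops at the enal and leaves the alkene geometry intact.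

Step 13
Reactants: 17 (2E)-3-(2-R*-1,3-oxazol-4-yl)but-2-enal
Product: 18 (3S,4R,5E)-3-methyl-6-(2-R*-1,3-oxazol-4-yl)hepta-1,5-dien-4-ol
Conditions: cis-2-butene, n-BuLi, KOtBu, THF, −78 → −45 °C; (+)-Ipc2BOMe, −78 °C; BF3·OEt2; then 17, −78 °C; NaOH, H2O2
Reagents that add atoms: (Z)-crotyldiisopinocampheylborane, made in the flask from cis-2-butene (C/C=C\C) and (+)-Ipc2BOMe, C/C=C\CB([C@H]1C[C@H]2C[C@H](C2(C)C)[C@@H]1C)[C@H]1C[C@H]2C[C@H](C2(C)C)[C@@H]1C
Why: Brown crotylboration; the (Z)-crotylborane reacts through a closed chair transition state, so its geometry becomes the 4,5-syn relationship, and the isopinocampheyl groups of the (−)-α-pinene series direct attack to the re face of the enal, which gives 4S,5R (target numbering). The enal is the only electrophile for an allylborane in 17.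

Step 14
Reactants: 18 (3S,4R,5E)-3-methyl-6-(2-R*-1,3-oxazol-4-yl)hepta-1,5-dien-4-ol
Product: 19 4-{(2E,4R,5S)-4-[(tert-butyldimethylsilyl)oxy]-5-methylhepta-2,6-dien-2-yl}-2-R*-1,3-oxazole
Conditions: TBSOTf, 2,6-lutidine, CH2Cl2, −78 °C
Reagents that add atoms: tert-butyldimethylsilyl triflate, CC(C)(C)[Si](C)(C)OS(=O)(=O)C(F)(F)F
Why: Silyl ether formation on the allylic secondary alcohol; the cold, buffered conditions spare the acetonide.

Step 15
Reactants: 19 4-{(2E,4R,5S)-4-[(tert-butyldimethylsilyl)oxy]-5-methylhepta-2,6-dien-2-yl}-2-R*-1,3-oxazole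
Product: 20 (2S,3S,4S,6S)-3-[(tert-butyldimethylsilyl)oxy]-4-methoxy-6-methyl-8-Q-octane-1,2-diol
Conditions: AcOH/THF/H2O (4:1:1), 40 °C
Reagents that add atoms: none
Why: Acid-catalysed hydrolysis of a terminal isopropylidene acetal; dilute acetic acid should cleave the unhindered terminal acetonide faster than the two hindered secondary silyl ethers.

Step 16
Reactants: 20 (2S,3S,4S,6S)-3-[(tert-butyldimethylsilyl)oxy]-4-methoxy-6-methyl-8-Q-octane-1,2-diol
Product: 22 (2E,4S,5S,6S,8S)-5-[(tert-butyldimethylsilyl)oxy]-4-hydroxy-6-methoxy-2,8-dimethyl-10-Q-dec-2-enal, via hydroxy aldehyde 21 (not isolated)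
Conditions: TEMPO (20 mol %), PhI(OAc)2, Ph3P=C(CH3)CHO, CH2Cl2, rt → 40 °C
Reagents that add atoms: 2-(triphenylphosphoranylidene)propanal, CC(C=O)=P(c1ccccc1)(c1ccccc1)c1ccccc1
Why: Tandem oxidation–Wittig olefination; the oxoammonium oxidant takes the primary hydroxyl of the 1,2-diol in preference to the hindered secondary one, and the stabilised ylide traps the α-hydroxy aldehyde as it forms, which limits its dimerisation and its enolisation at C17. Stabilised α-methyl ylides give the E trisubstituted alkene.

Step 17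
Reactants: 22 (2E,4S,5S,6S,8S)-5-[(tert-butyldimethylsilyl)oxy]-4-hydroxy-6-methoxy-2,8-dimethyl-10-Q-dec-2-enal
Product: 23 (2E,4S,5R,6S,8S)-5-[(tert-butyldimethylsilyl)oxy]-6-methoxy-2,8-dimethyl-1-oxo-10-Q-dec-2-en-4-yl prop-2-enoate
Conditions: acryloyl chloride, iPr2NEt, CH2Cl2, −78 → −20 °C
Reagents that add atoms: acryloyl chloride, C=CC(Cl)=O
Why: Esterification of the only free hydroxyl (O17) with an acid chloride and a hindered amine; it brings in C1–C2 and caps O17 in one operation.

Step 18
Reactants: 23 (2E,4S,5R,6S,8S)-5-[(tert-butyldimethylsilyl)oxy]-6-methoxy-2,8-dimethyl-1-oxo-10-Q-dec-2-en-4-yl prop-2-enoate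
Product: 24 (2E)-2-methyl-3-(core)prop-2-enal
Conditions: (H2IMes)(PCy3)Cl2Ru=CHPh (second-generation Grubbs catalyst, 10 mol %), toluene (1 mM), 80 °C
Reagents that add atoms: none
Why: Ring-closing olefin metathesis between the monosubstituted C3 alkene and the acrylate closes the 18-membered ring at C2=C3, and large-ring enoates form as the E isomers. The two trisubstituted alkenes (C6=C7 and the enal C18=C19) are too hindered or too electron-poor to compete, and the skipped diene is not yet present.

Step 19
Reactants: 24 (2E)-2-methyl-3-(core)prop-2-enal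
Product: 25 (2E)-2-methyl-3-(core)prop-2-en-1-ol
Conditions: NaBH4, CeCl3·7H2O, MeOH/THF, −40 °C
Reagents that add atoms: none
Why: Luche reduction; the borohydride/cerium chloride system reduces the enal carbonyl 1,2-selectively and leaves the macrocyclic enoate and lactone alone.

Step 20
Reactants: 25 (2E)-2-methyl-3-(core)prop-2-en-1-ol
Product: 26 17-[(1E)-3-bromo-2-methylprop-1-en-1-yl] derivative of the core
Conditions: CBr4, PPh3, CH2Cl2, −20 → 0 °C
Reagents that add atoms: carbon tetrabromide, BrC(Br)(Br)Br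
Why: Appel bromination of a primary allylic alcohol; the E alkene keeps O17 and C20 apart, so neither acyl transfer nor allylic transposition is expected at low temperature.

Step 21
Reactants: 27 [(2R)-2-methyloxiran-2-yl]methanol
Product: 28 (2S)-2-methylpent-4-yne-1,2-diol
Conditions: LiC≡CH·H2NCH2CH2NH2 (2.5 equiv), DMSO, 0 °C → rt; aq. NH4Cl
Reagents that add atoms: lithium acetylide–ethylenediamine complex, [Li+].[C-]#C.NCCN
Why: SN2 opening of the epoxide by an acetylide at the unsubstituted carbon; C24 is not touched, so the configuration of 27 is carried into 28 (the descriptor changes from R to S only because the priorities change). One equivalent of acetylide is spent on the hydroxyl.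

Step 22
Reactants: 28 (2S)-2-methylpent-4-yne-1,2-diol
Product: 29 (2S)-2-hydroxy-2-methylpent-4-ynoic acid
Conditions: TEMPO (cat.), NaOCl (cat.), NaClO2, MeCN/phosphate buffer pH 6.7, 35 °C
Reagents that add atoms: sodium chlorite, [Na+].[O-]Cl=O
Why: TEMPO-catalysed oxidation with chlorite as terminal oxidant takes the primary alcohol to the acid; the tertiary alcohol cannot be oxidised, and the terminal alkyne is inert at this pH.

Step 23
Reactants: 29 (2S)-2-hydroxy-2-methylpent-4-ynoic acid
Product: 30 2-(trimethylsilyl)ethyl (2S)-2-hydroxy-2-methylpent-4-ynoate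
Conditions: Me3SiCH2CH2OH, EDC·HCl, DMAP (cat.), CH2Cl2, 0 °C → rt
Reagents that add atoms: 2-(trimethylsilyl)ethanol, C[Si](C)(C)CCO
Why: Steglich-type carbodiimide esterification; the tertiary hydroxyl is too hindered to compete with the primary alcohol, and the ester can later be removed with fluoride.

Step 24
Reactants: 26 17-[(1E)-3-bromo-2-methylprop-1-en-1-yl] derivative of the core; 30 2-(trimethylsilyl)ethyl (2S)-2-hydroxy-2-methylpent-4-ynoate
Product: 31 2-(trimethylsilyl)ethyl (2S,7E)-2-hydroxy-2,7-dimethyl-8-(core)oct-7-en-4-ynoate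
Conditions: CuI, NaI, K2CO3, DMF, rt
Reagents that add atoms: none
Why: Copper-mediated coupling of a terminal alkyne with a primary allylic halide gives the skipped enyne by substitution at C20; the carbonate base is too weak to enolise the esters, and the tertiary hydroxyl does not interfere.

Step 25
Reactants: 31 2-(trimethylsilyl)ethyl (2S,7E)-2-hydroxy-2,7-dimethyl-8-(core)oct-7-en-4-ynoate
Product: 32 2-(trimethylsilyl)ethyl (2S,4Z,7E)-2-hydroxy-2,7-dimethyl-8-(core)octa-4,7-dienoate
Conditions: H2 (1 atm), Pd/CaCO3 poisoned with Pb(OAc)2 (Lindlar catalyst), quinoline, EtOAc, rt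
Reagents that add atoms: none
Why: Lindlar semi-hydrogenation; syn addition of one equivalent of hydrogen on the poisoned palladium surface gives the 21Z alkene, while trisubstituted and conjugated alkenes react much more slowly.

Step 26
Reactants: 32 2-(trimethylsilyl)ethyl (2S,4Z,7E)-2-hydroxy-2,7-dimethyl-8-(core)octa-4,7-dienoate
Product: 33 CNP0112511.2
Conditions: (Me2N)3S+ Me3SiF2− (TASF), DMF, 0 °C → rt; aq. NH4Cl
Reagents that add atoms: none
Why: Fluoride-induced desilylation; the difluorosilicate cleaves both silyl ethers and, by β-elimination of ethene, the 2-(trimethylsilyl)ethyl ester, under nearly neutral anhydrous conditions that should keep the acyl group on O17.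

## Compound list

1 | 4-methylcyclohexan-1-one | CC1CCC(=O)CC1 | starting material
2 | (4S)-2,2-dimethyl-1,3-dioxolane-4-carbaldehyde | O=C[C@@H]1COC(C)(C)O1 | starting material
3 | (2S,4S)-2-{(R)-[(4S)-2,2-dimethyl-1,3-dioxolan-4-yl](hydroxy)methyl}-4-methylcyclohexan-1-one | O=C1[C@H]([C@@H](O)[C@@H]2COC(C)(C)O2)C[C@@H](C)CC1 | intermediate
4 | (2S,4S)-2-{(R)-[(tert-butyldimethylsilyl)oxy][(4S)-2,2-dimethyl-1,3-dioxolan-4-yl]methyl}-4-methylcyclohexan-1-one | O=C1[C@H]([C@@H](O[Si](C)(C)C(C)(C)C)[C@@H]2COC(C)(C)O2)C[C@@H](C)CC1 | intermediate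
5 | (5S,7S)-7-{(R)-[(tert-butyldimethylsilyl)oxy][(4S)-2,2-dimethyl-1,3-dioxolan-4-yl]methyl}-5-methyloxepan-2-one | O=C1O[C@H]([C@@H](O[Si](C)(C)C(C)(C)C)[C@@H]2COC(C)(C)O2)C[C@@H](C)CC1 | intermediate
6 | methyl (4S,6S,7R)-7-[(tert-butyldimethylsilyl)oxy]-7-[(4S)-2,2-dimethyl-1,3-dioxolan-4-yl]-6-hydroxy-4-methylheptanoate | COC(=O)CC[C@H](C)C[C@H](O)[C@@H](O[Si](C)(C)C(C)(C)C)[C@@H]1COC(C)(C)O1 | intermediate
7 | methyl (4S,6S,7R)-7-[(tert-butyldimethylsilyl)oxy]-7-[(4S)-2,2-dimethyl-1,3-dioxolan-4-yl]-6-methoxy-4-methylheptanoate | COC(=O)CC[C@H](C)C[C@H](OC)[C@@H](O[Si](C)(C)C(C)(C)C)[C@@H]1COC(C)(C)O1 | intermediate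
8 | (4S,6S,7R)-7-[(tert-butyldimethylsilyl)oxy]-7-[(4S)-2,2-dimethyl-1,3-dioxolan-4-yl]-6-methoxy-4-methylheptanoic acid | OC(=O)CC[C@H](C)C[C@H](OC)[C@@H](O[Si](C)(C)C(C)(C)C)[C@@H]1COC(C)(C)O1 | intermediate
9 | methyl L-serinate hydrochloride | Cl.COC(=O)[C@@H](N)CO | starting material
10 | methyl N-{(4S,6S,7R)-7-[(tert-butyldimethylsilyl)oxy]-7-[(4S)-2,2-dimethyl-1,3-dioxolan-4-yl]-6-methoxy-4-methylheptanoyl}-L-serinate | COC(=O)[C@H](CO)NC(=O)CC[C@H](C)C[C@H](OC)[C@@H](O[Si](C)(C)C(C)(C)C)[C@@H]1COC(C)(C)O1 | intermediate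
11 | methyl (4S)-2-R*-4,5-dihydro-1,3-oxazole-4-carboxylate | COC(=O)[C@@H]1COC(CC[C@H](C)C[C@H](OC)[C@@H](O[Si](C)(C)C(C)(C)C)[C@@H]2COC(C)(C)O2)=N1 | intermediate (not isolated)
12 | methyl 2-R*-1,3-oxazole-4-carboxylate | COC(=O)c1coc(CC[C@H](C)C[C@H](OC)[C@@H](O[Si](C)(C)C(C)(C)C)[C@@H]2COC(C)(C)O2)n1 | intermediate
13 | N-methoxy-N-methyl-2-R*-1,3-oxazole-4-carboxamide | CON(C)C(=O)c1coc(CC[C@H](C)C[C@H](OC)[C@@H](O[Si](C)(C)C(C)(C)C)[C@@H]2COC(C)(C)O2)n1 | intermediate (not isolated)
14 | 1-(2-R*-1,3-oxazol-4-yl)ethan-1-one | CC(=O)c1coc(CC[C@H](C)C[C@H](OC)[C@@H](O[Si](C)(C)C(C)(C)C)[C@@H]2COC(C)(C)O2)n1 | intermediate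
15 | ethyl (2E)-3-(2-R*-1,3-oxazol-4-yl)but-2-enoate | CCOC(=O)/C=C(\C)c1coc(CC[C@H](C)C[C@H](OC)[C@@H](O[Si](C)(C)C(C)(C)C)[C@@H]2COC(C)(C)O2)n1 | intermediate
16 | (2E)-3-(2-R*-1,3-oxazol-4-yl)but-2-en-1-ol | OC/C=C(\C)c1coc(CC[C@H](C)C[C@H](OC)[C@@H](O[Si](C)(C)C(C)(C)C)[C@@H]2COC(C)(C)O2)n1 | intermediate
17 | (2E)-3-(2-R*-1,3-oxazol-4-yl)but-2-enal | O=C/C=C(\C)c1coc(CC[C@H](C)C[C@H](OC)[C@@H](O[Si](C)(C)C(C)(C)C)[C@@H]2COC(C)(C)O2)n1 | intermediate
18 | (3S,4R,5E)-3-methyl-6-(2-R*-1,3-oxazol-4-yl)hepta-1,5-dien-4-ol | C=C[C@H](C)[C@@H](O)/C=C(\C)c1coc(CC[C@H](C)C[C@H](OC)[C@@H](O[Si](C)(C)C(C)(C)C)[C@@H]2COC(C)(C)O2)n1 | intermediate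
19 | 4-{(2E,4R,5S)-4-[(tert-butyldimethylsilyl)oxy]-5-methylhepta-2,6-dien-2-yl}-2-R*-1,3-oxazole | C=C[C@H](C)[C@@H](O[Si](C)(C)C(C)(C)C)/C=C(\C)c1coc(CC[C@H](C)C[C@H](OC)[C@@H](O[Si](C)(C)C(C)(C)C)[C@@H]2COC(C)(C)O2)n1 | intermediate
20 | (2S,3S,4S,6S)-3-[(tert-butyldimethylsilyl)oxy]-4-methoxy-6-methyl-8-Q-octane-1,2-diol | C=C[C@H](C)[C@@H](O[Si](C)(C)C(C)(C)C)/C=C(\C)c1coc(CC[C@H](C)C[C@H](OC)[C@@H](O[Si](C)(C)C(C)(C)C)[C@@H](O)CO)n1 | intermediate
21 | (2R,3S,4S,6S)-3-[(tert-butyldimethylsilyl)oxy]-2-hydroxy-4-methoxy-6-methyl-8-Q-octanal | C=C[C@H](C)[C@@H](O[Si](C)(C)C(C)(C)C)/C=C(\C)c1coc(CC[C@H](C)C[C@H](OC)[C@@H](O[Si](C)(C)C(C)(C)C)[C@@H](O)C=O)n1 | intermediate (not isolated)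
22 | (2E,4S,5S,6S,8S)-5-[(tert-butyldimethylsilyl)oxy]-4-hydroxy-6-methoxy-2,8-dimethyl-10-Q-dec-2-enal | C=C[C@H](C)[C@@H](O[Si](C)(C)C(C)(C)C)/C=C(\C)c1coc(CC[C@H](C)C[C@H](OC)[C@@H](O[Si](C)(C)C(C)(C)C)[C@@H](O)/C=C(\C)C=O)n1 | intermediate
23 | (2E,4S,5R,6S,8S)-5-[(tert-butyldimethylsilyl)oxy]-6-methoxy-2,8-dimethyl-1-oxo-10-Q-dec-2-en-4-yl prop-2-enoate | C=C[C@H](C)[C@@H](O[Si](C)(C)C(C)(C)C)/C=C(\C)c1coc(CC[C@H](C)C[C@H](OC)[C@@H](O[Si](C)(C)C(C)(C)C)[C@@H](OC(=O)C=C)/C=C(\C)C=O)n1 | intermediate
24 | (2E)-2-methyl-3-(core)prop-2-enal (5,16-bis-TBS macrolactone with the C18=C19 enal) | CO[C@H]1C[C@@H](C)CCc2nc(co2)/C(C)=C/[C@H](O[Si](C)(C)C(C)(C)C)[C@@H](C)/C=C/C(=O)O[C@@H](/C=C(\C)C=O)[C@@H]1O[Si](C)(C)C(C)(C)C | intermediate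
25 | (2E)-2-methyl-3-(core)prop-2-en-1-ol | CO[C@H]1C[C@@H](C)CCc2nc(co2)/C(C)=C/[C@H](O[Si](C)(C)C(C)(C)C)[C@@H](C)/C=C/C(=O)O[C@@H](/C=C(\C)CO)[C@@H]1O[Si](C)(C)C(C)(C)C | intermediate
26 | 17-[(1E)-3-bromo-2-methylprop-1-en-1-yl] derivative of the core | CO[C@H]1C[C@@H](C)CCc2nc(co2)/C(C)=C/[C@H](O[Si](C)(C)C(C)(C)C)[C@@H](C)/C=C/C(=O)O[C@@H](/C=C(\C)CBr)[C@@H]1O[Si](C)(C)C(C)(C)C | intermediate
27 | [(2R)-2-methyloxiran-2-yl]methanol | C[C@@]1(CO)CO1 | starting material
28 | (2S)-2-methylpent-4-yne-1,2-diol | C#CC[C@](C)(O)CO | intermediate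
29 | (2S)-2-hydroxy-2-methylpent-4-ynoic acid | C#CC[C@](C)(O)C(=O)O | intermediate
30 | 2-(trimethylsilyl)ethyl (2S)-2-hydroxy-2-methylpent-4-ynoate | C#CC[C@](C)(O)C(=O)OCC[Si](C)(C)C | intermediate
31 | 2-(trimethylsilyl)ethyl (2S,7E)-2-hydroxy-2,7-dimethyl-8-(core)oct-7-en-4-ynoate | CO[C@H]1C[C@@H](C)CCc2nc(co2)/C(C)=C/[C@H](O[Si](C)(C)C(C)(C)C)[C@@H](C)/C=C/C(=O)O[C@@H](/C=C(\C)CC#CC[C@](C)(O)C(=O)OCC[Si](C)(C)C)[C@@H]1O[Si](C)(C)C(C)(C)C | intermediate
32 | 2-(trimethylsilyl)ethyl (2S,4Z,7E)-2-hydroxy-2,7-dimethyl-8-(core)octa-4,7-dienoate | CO[C@H]1C[C@@H](C)CCc2nc(co2)/C(C)=C/[C@H](O[Si](C)(C)C(C)(C)C)[C@@H](C)/C=C/C(=O)O[C@@H](/C=C(\C)C/C=C\C[C@](C)(O)C(=O)OCC[Si](C)(C)C)[C@@H]1O[Si](C)(C)C(C)(C)C | intermediate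
33 | CNP0112511.2: (2S,4Z,7E)-2-hydroxy-2,7-dimethyl-8-(macrolide-17-yl)octa-4,7-dienoic acid, the ring as in "core" with free 5- and 16-hydroxyls (4S,5R,13S,15S,16R,17S; 2E,6E) | CO[C@H]1C[C@@H](C)CCc2nc(co2)/C(C)=C/[C@H](O)[C@@H](C)/C=C/C(=O)O[C@@H](/C=C(\C)C/C=C\C[C@](C)(O)C(=O)O)[C@@H]1O | target

## Step count and risks

Total: 26 steps. Longest linear sequence: 23 steps (steps 1–20 and 24–26); the alkyne branch is 3 steps (21–23).

**Step 1 (key step).** The likely failure is incomplete discrimination between the two enantiotopic α-carbons (C13 is remote from the bond being formed). Slow turnover could also allow the aldehyde to enolise or the axial C15 substituent to epimerise. Fallback, from 1 back to 3: make the same C15–C16 bond under substrate control. Ketone 1 is deprotonated with LiN[(R)-CH(CH3)Ph]2 in the presence of Me3SiCl (the antipodal amide if the sense proved opposite) to give trimethyl{[(4S)-4-methylcyclohex-1-en-1-yl]oxy}silane F1. MeLi releases the lithium enolate, which adds to 2 at −78 °C through a chair transition state (anti aldol, Felkin–Anh face, axial attack trans to the methyl) to return to 3.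

**Step 16.** The oxidation may not stop cleanly: glycol cleavage of the 1,2-diol, enolisation of the α-hydroxy aldehyde with loss of C17, or a slow Wittig step that lets the aldehyde dimerise. Fallback, from 20 back to 23: the primary hydroxyl is silylated with Et3SiCl/imidazole to (2S,3S,4S,6S)-3-[(tert-butyldimethylsilyl)oxy]-4-methoxy-6-methyl-8-Q-1-[(triethylsilyl)oxy]octan-2-ol F3. O17 is acylated with acryloyl chloride to the acrylate F4. Swern oxidation, which converts primary triethylsilyl ethers directly into aldehydes, gives the α-acryloyloxy aldehyde F5, and the same ylide converts F5 into 23.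

**Step 18.** Ring closure may lose to intermolecular metathesis of the C3 vinyl groups, to catalyst binding by the oxazole nitrogen, or to closure of the acrylate onto C18=C19 (a butenolide with loss of the enal). Fallback, from 22 back to 24: cross-metathesis of the C3 vinyl group of 22 with acrylic acid, using (H2IMes)Cl2Ru=CH(2-iPrO-C6H4) (second-generation Hoveyda–Grubbs catalyst), gives the (2E)-seco acid F6. Yamaguchi macrolactonisation (2,4,6-trichlorobenzoyl chloride, Et3N, then DMAP at high dilution) onto O17, the only free hydroxyl, gives 24.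

**Step 4.** The C15 alkoxide formed on methanolysis may take the silyl group from O16 (1,2-silyl migration), and the hydroxy ester may relactonise on concentration. Fallback, from 5 back to 7: the lactone is hydrolysed with LiOH in aqueous THF at 0 °C, where the C15 hydroxyl stays protonated, to (4S,6S,7R)-7-[(tert-butyldimethylsilyl)oxy]-7-[(4S)-2,2-dimethyl-1,3-dioxolan-4-yl]-6-hydroxy-4-methylheptanoic acid F2. Carboxylate and hydroxyl are then methylated together with excess Me3OBF4 and 1,8-bis(dimethylamino)naphthalene, which gives 7 directly.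

**Step 26.** The freed O16 alkoxide may attack the lactone carbonyl (acyl shift from O17, ring contraction), or the hindered C16 silyl ether may be cleaved too slowly. Fallback, from 32 back to 33: the two silyl ethers are first removed with HF·pyridine buffered with pyridine in THF, which forms no alkoxide, to give the 2-(trimethylsilyl)ethyl ester of the target F7. A short treatment with (Me2N)3S+ Me3SiF2− at 0 °C then only has to cleave the ester.

## Further compounds

F1 | step 1 | trimethyl{[(4S)-4-methylcyclohex-1-en-1-yl]oxy}silane | C[Si](C)(C)OC1=CC[C@@H](C)CC1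
F2 | step 4 | (4S,6S,7R)-7-[(tert-butyldimethylsilyl)oxy]-7-[(4S)-2,2-dimethyl-1,3-dioxolan-4-yl]-6-hydroxy-4-methylheptanoic acid | OC(=O)CC[C@H](C)C[C@H](O)[C@@H](O[Si](C)(C)C(C)(C)C)[C@@H]1COC(C)(C)O1
F3 | step 16 | (2S,3S,4S,6S)-3-[(tert-butyldimethylsilyl)oxy]-4-methoxy-6-methyl-8-Q-1-[(triethylsilyl)oxy]octan-2-ol | C=C[C@H](C)[C@@H](O[Si](C)(C)C(C)(C)C)/C=C(\C)c1coc(CC[C@H](C)C[C@H](OC)[C@@H](O[Si](C)(C)C(C)(C)C)[C@@H](O)CO[Si](CC)(CC)CC)n1
F4 | step 16 | (2S,3R,4S,6S)-3-[(tert-butyldimethylsilyl)oxy]-4-methoxy-6-methyl-8-Q-1-[(triethylsilyl)oxy]octan-2-yl prop-2-enoate | C=C[C@H](C)[C@@H](O[Si](C)(C)C(C)(C)C)/C=C(\C)c1coc(CC[C@H](C)C[C@H](OC)[C@@H](O[Si](C)(C)C(C)(C)C)[C@@H](OC(=O)C=C)CO[Si](CC)(CC)CC)n1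
F5 | step 16 | (2R,3R,4S,6S)-3-[(tert-butyldimethylsilyl)oxy]-4-methoxy-6-methyl-1-oxo-8-Q-octan-2-yl prop-2-enoate | C=C[C@H](C)[C@@H](O[Si](C)(C)C(C)(C)C)/C=C(\C)c1coc(CC[C@H](C)C[C@H](OC)[C@@H](O[Si](C)(C)C(C)(C)C)[C@@H](OC(=O)C=C)C=O)n1
F6 | step 18 | (2E)-seco acid: 22 with its terminal =CH2 replaced by =CH–CO2H (C1 acid, O17 free) | OC(=O)/C=C/[C@H](C)[C@@H](O[Si](C)(C)C(C)(C)C)/C=C(\C)c1coc(CC[C@H](C)C[C@H](OC)[C@@H](O[Si](C)(C)C(C)(C)C)[C@@H](O)/C=C(\C)C=O)n1
F7 | step 26 | 2-(trimethylsilyl)ethyl ester of CNP0112511.2 (5- and 16-hydroxyls free) | CO[C@H]1C[C@@H](C)CCc2nc(co2)/C(C)=C/[C@H](O)[C@@H](C)/C=C/C(=O)O[C@@H](/C=C(\C)C/C=C\C[C@](C)(O)C(=O)OCC[Si](C)(C)C)[C@@H]1O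
A1 | alternative 1 | fully protected macrolide (TBS ethers on O5 and O16, triethylsilyl ether on O24, 2-(trimethylsilyl)ethyl ester) | CO[C@H]1C[C@@H](C)CCc2nc(co2)/C(C)=C/[C@H](O[Si](C)(C)C(C)(C)C)[C@@H](C)/C=C/C(=O)O[C@@H](/C=C(\C)C/C=C\C[C@](C)(O[Si](CC)(CC)CC)C(=O)OCC[Si](C)(C)C)[C@@H]1O[Si](C)(C)C(C)(C)C
A2 | alternative 1 | open-chain C17 ester with an (E)-alkenyl tributylstannane at C7 and an oxazol-4-yl triflate at C8, protected as A1 | CCCC[Sn](CCCC)(CCCC)/C(C)=C/[C@H](O[Si](C)(C)C(C)(C)C)[C@@H](C)/C=C/C(=O)O[C@@H](/C=C(\C)C/C=C\C[C@](C)(O[Si](CC)(CC)CC)C(=O)OCC[Si](C)(C)C)[C@H](O[Si](C)(C)C(C)(C)C)[C@H](C[C@@H](C)CCc1nc(OS(=O)(=O)C(F)(F)F)co1)OC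
A3 | alternative 2 | (2R,3S,4E)-6-[(tert-butyldiphenylsilyl)oxy]-2-[(4-methoxyphenyl)methoxy]-3-methylhex-4-enoic acid | OC(=O)[C@H](OCc1ccc(OC)cc1)[C@@H](C)/C=C/CO[Si](c1ccccc1)(c1ccccc1)C(C)(C)C
A4 | alternative 2 | (2S,3E)-1-[(tert-butyldiphenylsilyl)oxy]pent-3-en-2-yl 2-[(4-methoxyphenyl)methoxy]acetate | C/C=C/[C@@H](CO[Si](c1ccccc1)(c1ccccc1)C(C)(C)C)OC(=O)COCc1ccc(OC)cc1
A5 | alternative 3 | (2R,5S)-2-tert-butyl-5-[(5E)-6-iodo-5-methylhex-5-en-2-yn-1-yl]-5-methyl-1,3-dioxolan-4-one | C[C@@]1(CC#CC/C(C)=C/I)O[C@@H](C(C)(C)C)OC1=O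
A6 | alternative 3 | (2R,5R)-2-tert-butyl-5-methyl-1,3-dioxolan-4-one | C[C@H]1O[C@@H](C(C)(C)C)OC1=O
A7 | alternative 3 | (1E)-6-bromo-1-iodo-2-methylhex-1-en-4-yne | BrCC#CC/C(C)=C/I
A8 | alternative 3 | (R)-lactic acid | C[C@@H](O)C(=O)O
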